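The five-membered ring is closed across its C4–C5 bond, read as an aldol bond: ring-fusion C5 lies alpha to oxygenated C6, and C4 is a tertiary carbinol carrying isopropyl, i.e. a former isopropyl ketone. In the key step SmI2 reduces an α-bromo γ-lactone, in which C6 is the carbonyl tied to the C10 oxygen, to a samarium enolate that closes the cyclopentane onto the pendant ketone and sets C4 and C5 in one operation. The precursor is a butenolide-derived bromolactone whose quaternary C1 carries methyl, vinyl-bearing C10 and the silyloxy keto chain C2–C4. Methallyl addition and ring-closing metathesis then build the cycloheptene.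

Key step: step 8

Remark: atoms are numbered as in daucanes: C1 quaternary ring-fusion carbon (CH3), C2 CH(OH), C3 CH2, C4 C(OH)(iPr), C5 ring-fusion CH, C6 (next to C5) and C10 (next to C1) the two angeloyloxy carbons, C7 CH2, C8=C9 the ring alkene (CH3 on C8).

Step 1
Reactants: 1 ethyl propiolate; 2 acrolein
Product: 3 ethyl (4R)-4-hydroxyhex-5-en-2-ynoate
Conditions: Me2Zn (3 equiv), (S,S)-ProPhenol (20 mol%), Ph3PO (40 mol%), toluene, 0 °C; aq. NH4Cl
Reagents that add atoms: none
Why: Zn–ProPhenol-catalysed enantioselective alkynylation of an aldehyde, in which the dinuclear zinc complex holds acrolein and the zinc acetylide of 1 and should deliver the alkynyl group to the Si face, setting the C10 carbinol as R.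

Step 2
Reactants: 3 ethyl (4R)-4-hydroxyhex-5-en-2-ynoate
Product: 5 (5R)-5-ethenyl-4-methylfuran-2(5H)-one, via Z hydroxy enoate 4 (not isolated)
Conditions: Me2CuLi (2.5 equiv, from CuI and MeLi), THF, −78 °C; aq. NH4Cl, −78 °C to rt
Reagents that add atoms: lithium dimethylcuprate, [Li+].C[Cu-]C
Why: Syn carbocupration of the ynoate puts the methyl group on C1 cis to the new vinylic hydrogen on C5, so the Z γ-hydroxy enoate lactonises to the butenolide (cuprate addition then lactonisation) and the C10 stereocentre is untouched.

Step 3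
Reactants: 5 (5R)-5-ethenyl-4-methylfuran-2(5H)-one; 6 1,3-dioxolane
Product: 7 (4S,5R)-4-(1,3-dioxolan-2-yl)-5-ethenyl-4-methyloxolan-2-one
Conditions: (nBu4N)4W10O32 (2 mol%), MeCN/6 1:1, 390 nm LEDs, rt
Reagents that add atoms: none
Why: Decatungstate hydrogen-atom transfer from the acetal C–H of 6 gives the nucleophilic 2-dioxolanyl radical, whose Giese addition to the butenolide β-carbon C1 (photocatalytic hydroalkylation) should occur anti to the C10 vinyl group, setting quaternary C1 with methyl cis and the masked formyl carbon C2 trans to vinyl.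

Step 4
Reactants: 7 (4S,5R)-4-(1,3-dioxolan-2-yl)-5-ethenyl-4-methyloxolan-2-one
Product: 9 (4S,5R)-3-bromo-4-(1,3-dioxolan-2-yl)-5-ethenyl-4-methyloxolan-2-one (both C3 epimers), via lithium enolate 8 (not isolated)
Conditions: LiN(iPr)2 (1.1 equiv), THF, −78 °C; then BrCCl2CCl2Br, −78 °C
Reagents that add atoms: 1,2-dibromotetrachloroethane, BrC(Cl)(Cl)C(Cl)(Cl)Br
Why: Kinetic deprotonation at C5, the only α-position of the lactone, and electrophilic bromination of the enolate (enolate α-halogenation) install the handle for later reductive enolate formation; the C5 configuration is irrelevant because C5 becomes sp2 again in step 8.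

Step 5
Reactants: 9 (4S,5R)-3-bromo-4-(1,3-dioxolan-2-yl)-5-ethenyl-4-methyloxolan-2-one
Product: 10 (2R,3S)-4-bromo-2-ethenyl-3-methyl-5-oxooxolane-3-carbaldehyde (both C4 epimers)
Conditions: 2 M HCl, THF, 40 °C
Reagents that add atoms: water, O
Why: Acid-catalysed acetal hydrolysis frees the C2 aldehyde, which cannot epimerise because C1 is quaternary, while the lactone and the secondary bromide tolerate aqueous acid.

Step 6
Reactants: 10 (2R,3S)-4-bromo-2-ethenyl-3-methyl-5-oxooxolane-3-carbaldehyde; 11 3-methylbutan-2-one
Product: 13 (4R,5R)-3-bromo-5-ethenyl-4-[(1R)-1-hydroxy-4-methyl-3-oxopentyl]-4-methyloxolan-2-one (both C3 epimers), via boron enolate 12 (not isolated)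
Conditions: 11, (–)-Ipc2BCl, Et3N, Et2O, 0 °C; then 10, −78 to −20 °C; H2O2, pH 7 buffer, MeOH, 0 °C
Reagents that add atoms: none
Why: Paterson boron aldol reaction, in which (–)-Ipc2BCl/Et3N enolises 11 at its methyl group and the isopinocampheyl ligands should steer the enolate to the Re face of the non-enolisable aldehyde through a cyclic transition state, giving the R carbinol at C2 as in 24 while the neutral boron enolate leaves the bromolactone untouched.

Step 7
Reactants: 13 (4R,5R)-3-bromo-5-ethenyl-4-[(1R)-1-hydroxy-4-methyl-3-oxopentyl]-4-methyloxolan-2-one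
Product: 14 tert-butyldimethylsilyl ether of 13 (C2–OTBS)
Conditions: TBSOTf, 2,6-lutidine, CH2Cl2, −78 °C
Reagents that add atoms: tert-butyldimethylsilyl triflate, CC(C)(C)[Si](C)(C)OS(=O)(=O)C(F)(F)F
Why: Silylation with the reactive triflate protects the hindered C2 hydroxyl at low temperature before it can translactonise onto C6, and keeps it out of the later acylation.

Step 8
Reactants: 14 tert-butyldimethylsilyl ether of 13
Product: 16 cis-fused bicyclic hydroxy lactone (cyclopentane C1–C5 fused to the γ-lactone; C4 OH syn to the lactone carbonyl; stereocentres C1, C2, C4, C5, C10 as in 24), via samarium enolate 15 (not isolated)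
Conditions: SmI2 (2.2 equiv), THF, −78 °C; aq. NH4Cl
Reagents that add atoms: none
Why: Two single-electron transfers from SmI2 cleave the C5–Br bond and give the enolate of trivalent samarium, which adds to the C4 ketone; the closest known reaction type is the SmI2-promoted intramolecular Reformatsky (aldol) cyclisation. The cyclopentane C1–C2–C3–C4–C5 closes in a 5-(enolexo)-exo-trig mode. C5 is set because the three-atom tether from quaternary C1 can only reach the enolate face on which it stands, which forces the cis ring fusion with H5 cis to the C1 methyl. C4 is set by samarium bridging the enolate oxygen and the ketone oxygen in a closed transition state, which should place the new hydroxyl syn to the C6 carbonyl and the isopropyl group on the convex face. The step needs the lactone enolate to form next to a more acidic β-silyloxy ketone; the C–Br bond as the only reducible site secures this without base, so neither ketone enolisation nor loss of the silyloxy group should compete.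

Step 9
Reactants: 16 cis-fused bicyclic hydroxy lactone; 17 2-methylallylmagnesium chloride
Product: 18 cyclopentane keto diol (C5 carries the 3-methylbut-3-enoyl group with C6 as ketone; C1 carries methyl and the 1-hydroxyprop-2-enyl group C10; open-chain tautomer drawn)
Conditions: 17 (3 equiv), THF, −78 °C; AcOH, −78 °C
Reagents that add atoms: none
Why: Grignard addition to the lactone carbonyl should stop at the magnesium hemiketal at −78 °C (mono-addition to a γ-lactone, one equivalent being used up by the tertiary hydroxyl), so that the acidic quench gives the methallyl ketone and frees the C10 hydroxyl without forming a stereocentre.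

Step 10
Reactants: 18 cyclopentane keto diol
Product: 19 cis-fused hydroazulenone (C6 ketone, C8=C9 alkene, C10 and C4 hydroxyls, C2–OTBS)
Conditions: second-generation Grubbs catalyst (5 mol%), CH2Cl2, 40 °C
Reagents that add atoms: none
Why: Ring-closing metathesis of the 1,1-disubstituted methallyl alkene with the vinyl group, held cis on the cyclopentane, closes the cycloheptene and forms the trisubstituted C8=C9 bond without touching a stereocentre.

Step 11
Reactants: 19 cis-fused hydroazulenone
Product: 20 dauc-8-ene-2,4,6,10-tetrol 2-O-TBS ether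
Conditions: Me4NBH(OAc)3, MeCN/AcOH, −30 °C
Reagents that add atoms: none
Why: Evans–Saksena hydroxyl-directed reduction, in which the borohydride bound to the C4 hydroxyl (the C10 hydroxyl lies on the same face) delivers hydride to the face of the ring ketone that carries C4, so the C6 hydroxyl should come out trans to C4 and cis to H5.

Step 12
Reactants: 20 dauc-8-ene-2,4,6,10-tetrol 2-O-TBS ether; 21 angelic acid
Product: 23 6,10-di-O-angeloyl derivative of 20, via mixed anhydride 22 (not isolated)
Conditions: 21 (6 equiv), 2,4,6-trichlorobenzoyl chloride, Et3N, toluene, rt; then 20, 80 °C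
Reagents that add atoms: none
Why: Yamaguchi esterification through the mixed anhydride without DMAP should acylate the two secondary hydroxyls at C6 and C10, leave the tertiary C4 hydroxyl free and keep the Z geometry of the angelate.

Step 13
Reactants: 23 6,10-di-O-angeloyl derivative of 20
Product: 24 target, 6,10-di-O-angeloyl-dauc-8-ene-2,4,6,10-tetrol
Conditions: HF·pyridine, pyridine/THF, 0 °C to rt
Reagents that add atoms: none
Why: Desilylation with buffered HF·pyridine removes the C2 silyl ether without base, so the angelates should neither migrate nor isomerise to tiglates.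

Compound list
1 | ethyl propiolate | C#CC(=O)OCC | starting material
2 | acrolein | C=CC=O | starting material
3 | ethyl (4R)-4-hydroxyhex-5-en-2-ynoate | CCOC(=O)C#C[C@H](O)C=C | intermediate
4 | ethyl (2Z,4R)-4-hydroxy-3-methylhexa-2,5-dienoate (not isolated) | CCOC(=O)/C=C(C)\[C@H](O)C=C | intermediate
5 | (5R)-5-ethenyl-4-methylfuran-2(5H)-one | O=C1O[C@H](C=C)C(C)=C1 | intermediate
6 | 1,3-dioxolane | C1COCO1 | starting material
7 | (4S,5R)-4-(1,3-dioxolan-2-yl)-5-ethenyl-4-methyloxolan-2-one | O=C1O[C@H](C=C)[C@@](C)(C2OCCO2)C1 | intermediate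
8 | lithium enolate of 7 (not isolated) | [Li]OC1=C[C@](C)(C2OCCO2)[C@@H](C=C)O1 | intermediate
9 | (4S,5R)-3-bromo-4-(1,3-dioxolan-2-yl)-5-ethenyl-4-methyloxolan-2-one, both C3 epimers | O=C1O[C@H](C=C)[C@@](C)(C2OCCO2)C1Br | intermediate
10 | (2R,3S)-4-bromo-2-ethenyl-3-methyl-5-oxooxolane-3-carbaldehyde, both C4 epimers | O=C1O[C@H](C=C)[C@@](C)(C=O)C1Br | intermediate
11 | 3-methylbutan-2-one | CC(=O)C(C)C | starting material
12 | diisopinocampheylboron enolate of 11 (not isolated) | C=C(OB([C@@H]1C[C@@H]2C[C@H]([C@H]1C)C2(C)C)[C@@H]1C[C@@H]2C[C@H]([C@H]1C)C2(C)C)C(C)C | intermediate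
13 | (4R,5R)-3-bromo-5-ethenyl-4-[(1R)-1-hydroxy-4-methyl-3-oxopentyl]-4-methyloxolan-2-one, both C3 epimers | O=C1O[C@H](C=C)[C@@](C)([C@H](O)CC(=O)C(C)C)C1Br | intermediate
14 | tert-butyldimethylsilyl ether of 13 (C2–OTBS) | O=C1O[C@H](C=C)[C@@](C)([C@H](O[Si](C)(C)C(C)(C)C)CC(=O)C(C)C)C1Br | intermediate
15 | samarium enolate of the lactone of 14, bromide lost (not isolated) | C=C[C@H]1OC(O[Sm](I)I)=C[C@]1(C)[C@H](O[Si](C)(C)C(C)(C)C)CC(=O)C(C)C | intermediate
16 | cis-fused bicyclic hydroxy lactone: 3-ethenyl-6-hydroxy-3a-methyl-6-(propan-2-yl)-4-(TBS-oxy)hexahydrocyclopenta[c]furan-1-one, stereocentres as in 24 | O=C1O[C@H](C=C)[C@@]2(C)[C@H](O[Si](C)(C)C(C)(C)C)C[C@](O)(C(C)C)[C@@H]12 | intermediate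
17 | 2-methylallylmagnesium chloride | C=C(C)C[Mg]Cl | starting material
18 | cyclopentane keto diol: C5 3-methylbut-3-enoyl, C1 methyl and 1-hydroxyprop-2-enyl, C2 OTBS, C4 OH and isopropyl, stereocentres as in 24 | C=C(C)CC(=O)[C@@H]1[C@@](O)(C(C)C)C[C@@H](O[Si](C)(C)C(C)(C)C)[C@]1(C)[C@H](O)C=C | intermediate
19 | cis-fused hydroazulenone: 4,10-dihydroxy-2-(TBS-oxy)dauc-8-en-6-one | O=C1CC(C)=C[C@@H](O)[C@@]2(C)[C@H](O[Si](C)(C)C(C)(C)C)C[C@](O)(C(C)C)[C@@H]12 | intermediate
20 | dauc-8-ene-2,4,6,10-tetrol 2-O-TBS ether | O[C@@H]1CC(C)=C[C@@H](O)[C@@]2(C)[C@H](O[Si](C)(C)C(C)(C)C)C[C@](O)(C(C)C)[C@@H]12 | intermediate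
21 | angelic acid, (Z)-2-methylbut-2-enoic acid | C/C=C(/C)C(=O)O | starting material
22 | angelic 2,4,6-trichlorobenzoic anhydride (not isolated) | C/C=C(/C)C(=O)OC(=O)c1c(Cl)cc(Cl)cc1Cl | intermediate
23 | 6,10-di-O-angeloyl-dauc-8-ene-2,4,6,10-tetrol 2-O-TBS ether | C/C=C(/C)C(=O)O[C@@H]1CC(C)=C[C@@H](OC(=O)/C(C)=C\C)[C@@]2(C)[C@H](O[Si](C)(C)C(C)(C)C)C[C@](O)(C(C)C)[C@@H]12 | intermediate
24 | 6,10-di-O-angeloyl-dauc-8-ene-2,4,6,10-tetrol (CNP0249167.1) | C/C=C(/C)C(=O)O[C@@H]1CC(C)=C[C@@H](OC(=O)/C(C)=C\C)[C@@]2(C)[C@H](O)C[C@](O)(C(C)C)[C@@H]12 | target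

Total step count: 13. Longest linear sequence: 13 steps (1 and 2 to 24).

Steps most likely to fail

Step 3. The radical addition may be too slow at the β,β-disubstituted carbon, so that hydrogen abstraction at C10 or oligomerisation takes over. The fallback sets out from 5 and comes back at 7. The C2 carbon is brought in as a silylmethyl nucleophile: (isopropoxydimethylsilyl)methylmagnesium chloride with CuBr·SMe2 and Me3SiCl in THF at −78 °C should add to 5 anti to the vinyl group and give the silylmethyl lactone F1. Tamao–Fleming oxidation (KF, KHCO3, H2O2, THF/MeOH) should give the hydroxymethyl lactone F2, which is oxidised at once with Dess–Martin periodinane to the formyl lactone F3. Acetalisation with ethylene glycol (PPTS, benzene, reflux) gives 7.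

Step 6. Facial selectivity at the α-quaternary aldehyde may be poor, because the reagent has to override an ill-defined substrate bias. The fallback sets out from 10 and comes back at 13; it makes no new compound (F0). Enamine catalysis replaces the boron enolate: L-proline (30 mol%) in 11/DMSO at rt (List–Barbas aldol) forms the enamine at the methyl group of 11 and directs it to the Re face of non-enolisable aldehydes, which again leads to the R carbinol at C2.

Step 12. Acylation of the two hindered secondary hydroxyls may stay incomplete, or the activated angelate may isomerise from Z to E. The fallback sets out from 20 and comes back at 23. The angelate double bonds are built on the substrate: esterification of both secondary hydroxyls with 2-[bis(2,2,2-trifluoroethoxy)phosphoryl]propanoic acid (DCC, DMAP, CH2Cl2) gives the bis(phosphonopropanoate) F4. Still–Gennari olefination with acetaldehyde (KN(SiMe3)2, 18-crown-6, THF, −78 °C) then forms both Z-trisubstituted enoates and gives 23.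

Further compounds
F1 | step 3 | silylmethyl lactone, (4S,5R)-5-ethenyl-4-methyl-4-{[dimethyl(propan-2-yloxy)silyl]methyl}oxolan-2-one | O=C1O[C@H](C=C)[C@@](C)(C[Si](C)(C)OC(C)C)C1
F2 | step 3 | hydroxymethyl lactone | O=C1O[C@H](C=C)[C@@](C)(CO)C1
F3 | step 3 | formyl lactone | O=C1O[C@H](C=C)[C@@](C)(C=O)C1
F0 | step 6 | none | none
F4 | step 12 | bis(phosphonopropanoate) of 20 | CC(C(=O)O[C@@H]1CC(C)=C[C@@H](OC(=O)C(C)P(=O)(OCC(F)(F)F)OCC(F)(F)F)[C@@]2(C)[C@H](O[Si](C)(C)C(C)(C)C)C[C@](O)(C(C)C)[C@@H]12)P(=O)(OCC(F)(F)F)OCC(F)(F)F
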